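Ring A is built last. The C4a–C5 and C8–C8a bonds are cut, so the benzo ring of the flavanone comes from a Diels–Alder benzannulation across the C5=C6 bond of a (2S)-2-aryl-5-(phenylsulfinyl)-2,3-dihydro-4H-pyran-4-one with 1-methoxy-3-trimethylsilyloxybutadiene. The step exploits the oxygen pattern of ring A, which carries oxygen only at C8a (the pyran O1) and at C7. The siloxy carbon of the diene becomes C7 and its termini become C8 and C5. Loss of silanol, methanol and benzenesulfenic acid then aromatises the ring in the same operation. The precursor already holds the complete B ring and the C2 stereocentre, set by a catalytic asymmetric hetero-Diels–Alder reaction of the B-ring aldehyde.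

Key step: step 10

Remarks on the chemistry:
- Ar = 3-[(E)-3-hydroxy-3-methylbut-1-en-1-yl]-4-methoxy-5-(3-methylbut-2-en-1-yl)phenyl; "salen" = N,N'-bis(3,5-di-tert-butylsalicylidene)cyclohexane-1,2-diamine.
- Assumption: the (S,S)-chromium complex of step 6 is taken to deliver the diene to the Si face of the aldehyde. If the first run shows the opposite sense, the (R,R)-complex is used without other change.
- Tributyl(phenylthio)stannane 17 is taken to be a catalogue reagent.
- The tertiary allylic alcohol is carried unprotected. Acid is therefore used only catalytically and cold (step 6) or dilute and aqueous (step 10). Any adventitious O-silylation by 12 should be reversed in these work-ups.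
- Sulfoxide 20 is used as the mixture of sulfur epimers, because sulfur is lost in step 10.

Step 1
Reactants: 1 3-bromo-4-hydroxybenzaldehyde; 2 allyl bromide
Product: 3 4-(allyloxy)-3-bromobenzaldehyde
Conditions: K2CO3, DMF, rt
Reagents that add atoms: allyl bromide (2), C=CCBr
Why: Williamson ether synthesis, in which the para-formyl phenoxide is alkylated at oxygen by the primary allylic bromide and nothing else in 1 is nucleophilic.

Step 2
Reactants: 3 4-(allyloxy)-3-bromobenzaldehyde
Product: 5 3-allyl-5-bromo-4-hydroxybenzaldehyde, via ortho-dienone 4 (not isolated)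
Conditions: N,N-diethylaniline, 200 °C
Reagents that add atoms: none
Why: Aromatic Claisen rearrangement, in which the [3,3]-shift delivers the allyl group to the only unsubstituted ortho carbon (C5) and dienone 4 tautomerises to the phenol, so the future prenyl chain arrives with an unbranched attachment.

Step 3
Reactants: 5 3-allyl-5-bromo-4-hydroxybenzaldehyde; 6 iodomethane
Product: 7 3-allyl-5-bromo-4-methoxybenzaldehyde
Conditions: MeI, K2CO3, DMF, rt → 40 °C
Reagents that add atoms: iodomethane (6), CI
Why: Williamson O-methylation of the hindered but acidic phenol with a small electrophile, the aldehyde, bromide and allyl group being inert.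

Step 4
Reactants: 7 3-allyl-5-bromo-4-methoxybenzaldehyde; 8 2-methylbut-2-ene
Product: 9 3-bromo-4-methoxy-5-(3-methylbut-2-en-1-yl)benzaldehyde
Conditions: (H2IMes)(PCy3)Cl2Ru=CHPh (3 mol%), 2-methylbut-2-ene/CH2Cl2, 40 °C, sealed
Reagents that add atoms: 2-methylbut-2-ene (8), CC=C(C)C
Why: Olefin cross-metathesis of a terminal allyl arene with a large excess of a trisubstituted alkene converts allyl into prenyl with loss of propene, and the aryl bromide and aldehyde do not interact with the ruthenium carbene.

Step 5
Reactants: 9 3-bromo-4-methoxy-5-(3-methylbut-2-en-1-yl)benzaldehyde; 10 2-methylbut-3-en-2-ol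
Product: 11 3-[(E)-3-hydroxy-3-methylbut-1-en-1-yl]-4-methoxy-5-(3-methylbut-2-en-1-yl)benzaldehyde (Ar–CHO)
Conditions: Pd(OAc)2 (3 mol%), P(o-tol)3 (6 mol%), Et3N, DMF, 100 °C
Reagents that add atoms: 2-methylbut-3-en-2-ol (10), C=CC(C)(C)O
Why: Mizoroki–Heck reaction, in which the aryl palladium species adds to the unhindered terminal carbon of 10 and syn β-hydride elimination gives the E-alkene; the tertiary carbinol has no hydrogen that would allow isomerisation to a ketone, and the trisubstituted prenyl alkene is too hindered to compete.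

Step 6
Reactants: 11 Ar–CHO; 12 (E)-1-methoxy-3-(trimethylsilyloxy)buta-1,3-diene
Product: 14 (2S)-2-Ar-2,3-dihydro-4H-pyran-4-one, via siloxy dihydropyran cycloadduct 13 (not isolated)
Conditions: (S,S)-(salen)Cr(III)BF4 (3 mol%), 4 Å MS, t-BuOMe, −30 °C; then TFA (5 mol%), CH2Cl2, −20 °C, 10 min; NaHCO3
Reagents that add atoms: (E)-1-methoxy-3-(trimethylsilyloxy)buta-1,3-diene (12), CO/C=C/C(=C)O[Si](C)(C)C
Why: Catalytic asymmetric hetero-Diels–Alder reaction of an aromatic aldehyde with a 1-methoxy-3-siloxydiene, in which the chiral chromium Lewis acid directs the diene to the Si face of the formyl group and so sets C2 as S, while the allylic acetal/silyl enol ether of 13 ionises under a trace of acid far faster than the tertiary allylic alcohol does.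

Step 7
Reactants: 14 (2S)-2-Ar-2,3-dihydro-4H-pyran-4-one; 15 iodine
Product: 16 (2S)-2-Ar-5-iodo-2,3-dihydro-4H-pyran-4-one
Conditions: I2 (2 equiv), pyridine/CH2Cl2, 0 °C → rt; aq. Na2S2O3
Reagents that add atoms: iodine (15), II
Why: α-Iodination of an enone with iodine/pyridine (pyridine adds at C6, the enolate is iodinated at C5, pyridine is eliminated), a reaction specific to the conjugated C5=C6 bond that should leave the isolated alkenes untouched under the buffered conditions.

Step 8
Reactants: 16 (2S)-2-Ar-5-iodo-2,3-dihydro-4H-pyran-4-one; 17 tributyl(phenylthio)stannane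
Product: 18 (2S)-2-Ar-5-(phenylthio)-2,3-dihydro-4H-pyran-4-one
Conditions: Pd2(dba)3 (2.5 mol%), Xantphos (5 mol%), toluene, 80 °C; aq. KF
Reagents that add atoms: tributyl(phenylthio)stannane (17), CCCC[Sn](CCCC)(CCCC)Sc1ccccc1
Why: Palladium-catalysed C–S cross-coupling of an alkenyl iodide with a tin thiolate (Stille-type), chosen because it runs without base or free thiolate, so that neither conjugate addition at C6 nor retro-oxa-Michael epimerisation of C2 can occur.

Step 9
Reactants: 18 (2S)-2-Ar-5-(phenylthio)-2,3-dihydro-4H-pyran-4-one; 19 3-chloroperoxybenzoic acid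
Product: 20 (2S)-2-Ar-5-(phenylsulfinyl)-2,3-dihydro-4H-pyran-4-one (both sulfur epimers)
Conditions: mCPBA (1.0 equiv), NaHCO3, CH2Cl2, −78 → −40 °C
Reagents that add atoms: 3-chloroperoxybenzoic acid (19), OOC(=O)c1cccc(Cl)c1
Why: Chemoselective sulfide-to-sulfoxide oxidation, in which one equivalent of peracid at low temperature should react at sulfur far faster than at the prenyl and styrenyl alkenes or the electron-poor C5=C6 bond, and the expected mixture of sulfur epimers is of no consequence.

Step 10
Reactants: 20 (2S)-2-Ar-5-(phenylsulfinyl)-2,3-dihydro-4H-pyran-4-one; 12 (E)-1-methoxy-3-(trimethylsilyloxy)buta-1,3-diene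
Product: 25 (2S)-7-hydroxy-2-Ar-2,3-dihydro-4H-chromen-4-one, via Diels–Alder adduct 21 (not isolated), via methoxy ketone 22 (not isolated), via sulfinyl enone 23 (not isolated), via dienone tautomer 24 (not isolated)
Conditions: 12 (3 equiv), Eu(fod)3 (5 mol%), toluene, 0 °C → rt; then 0.05 M HCl, THF–H2O, 0 °C; NaHCO3; then toluene, 60 °C
Reagents that add atoms: (E)-1-methoxy-3-(trimethylsilyloxy)buta-1,3-diene (12), CO/C=C/C(=C)O[Si](C)(C)C
Why: Proposed new method: a normal-demand [4+2] cycloaddition in which the sulfinyl group, chelated together with the C4 carbonyl by the lanthanide, activates the push–pull C5=C6 bond of 20, so that the nucleophilic CH2 terminus of 12 bonds to the oxygen-bearing β-carbon C6 (future C8a) and the methoxy terminus to the sulfinyl carbon C5 (future C4a); ring A is thereby closed as a six-membered carbocycle by an intermolecular cycloaddition that forms both C–C bonds suprafacially and gives a cis ring fusion. Dilute aqueous acid then hydrolyses the silyl enol ether of 21 to ketone 22 and eliminates methanol to enone 23, after which C5 is sp2 and the only hydrogen left syn to sulfur is H-8a (cis to the sulfinyl group because of the cis fusion); warming should bring about the sulfoxide syn-elimination (Ei) across C4a–C8a, and dienone 24 tautomerises to the C7 phenol. The closest known reactions are the Diels–Alder/aromatisation sequences of 2-sulfinyl enones and of chromones bearing an acceptor at C3 with 1-methoxy-3-siloxydienes, which give phenols by loss of methanol and a sulfenic acid; the dihydropyranone differs in being a less electron-poor, β-oxygenated enone, which is why the step is run with chelating Lewis-acid assistance. No stereocentre made here survives, since C4a, C5 and C8a are formed as mixtures and all end up sp2, while C2 is not touched because no base is present that could open the pyranone by a retro-oxa-Michael reaction. The step needs regioselectivity (oxygen at C7 and not at C6), secured by the matched polarisation of the diene terminus and the enone β-carbon, and chemoselectivity for the sulfinyl enone over the prenyl and styrenyl alkenes, secured by their lack of activation.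

Compound list
1 | 3-bromo-4-hydroxybenzaldehyde | O=Cc1ccc(O)c(Br)c1 | starting material
2 | allyl bromide | C=CCBr | starting material
3 | 4-(allyloxy)-3-bromobenzaldehyde | O=Cc1ccc(OCC=C)c(Br)c1 | intermediate
4 | 6-allyl-2-bromo-4-formylcyclohexa-2,4-dien-1-one (ortho-dienone, not isolated) | O=CC1=CC(CC=C)C(=O)C(Br)=C1 | intermediate
5 | 3-allyl-5-bromo-4-hydroxybenzaldehyde | O=Cc1cc(Br)c(O)c(CC=C)c1 | intermediate
6 | iodomethane | CI | starting material
7 | 3-allyl-5-bromo-4-methoxybenzaldehyde | COc1c(Br)cc(C=O)cc1CC=C | intermediate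
8 | 2-methylbut-2-ene | CC=C(C)C | starting material
9 | 3-bromo-4-methoxy-5-(3-methylbut-2-en-1-yl)benzaldehyde | COc1c(Br)cc(C=O)cc1CC=C(C)C | intermediate
10 | 2-methylbut-3-en-2-ol | C=CC(C)(C)O | starting material
11 | 3-[(E)-3-hydroxy-3-methylbut-1-en-1-yl]-4-methoxy-5-(3-methylbut-2-en-1-yl)benzaldehyde | COc1c(/C=C/C(C)(C)O)cc(C=O)cc1CC=C(C)C | intermediate
12 | (E)-1-methoxy-3-(trimethylsilyloxy)buta-1,3-diene | CO/C=C/C(=C)O[Si](C)(C)C | starting material
13 | (2S)-2-Ar-6-methoxy-4-(trimethylsilyloxy)-3,6-dihydro-2H-pyran (C6 epimers, not isolated) | COc1c(/C=C/C(C)(C)O)cc([C@@H]2CC(O[Si](C)(C)C)=CC(OC)O2)cc1CC=C(C)C | intermediate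
14 | (2S)-2-Ar-2,3-dihydro-4H-pyran-4-one | COc1c(/C=C/C(C)(C)O)cc([C@@H]2CC(=O)C=CO2)cc1CC=C(C)C | intermediate
15 | iodine | II | starting material
16 | (2S)-2-Ar-5-iodo-2,3-dihydro-4H-pyran-4-one | COc1c(/C=C/C(C)(C)O)cc([C@@H]2CC(=O)C(I)=CO2)cc1CC=C(C)C | intermediate
17 | tributyl(phenylthio)stannane | CCCC[Sn](CCCC)(CCCC)Sc1ccccc1 | starting material
18 | (2S)-2-Ar-5-(phenylthio)-2,3-dihydro-4H-pyran-4-one | COc1c(/C=C/C(C)(C)O)cc([C@@H]2CC(=O)C(Sc3ccccc3)=CO2)cc1CC=C(C)C | intermediate
19 | 3-chloroperoxybenzoic acid | OOC(=O)c1cccc(Cl)c1 | starting material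
20 | (2S)-2-Ar-5-(phenylsulfinyl)-2,3-dihydro-4H-pyran-4-one (sulfur epimers) | COc1c(/C=C/C(C)(C)O)cc([C@@H]2CC(=O)C(S(=O)c3ccccc3)=CO2)cc1CC=C(C)C | intermediate
21 | (2S)-2-Ar-5-methoxy-4a-(phenylsulfinyl)-7-(trimethylsilyloxy)-2,3,4a,5,8,8a-hexahydro-4H-chromen-4-one (cis-fused, mixture at C4a, C5, C8a and S, not isolated) | COc1c(/C=C/C(C)(C)O)cc([C@@H]2CC(=O)C3(S(=O)c4ccccc4)C(OC)C=C(O[Si](C)(C)C)CC3O2)cc1CC=C(C)C | intermediate
22 | (2S)-2-Ar-5-methoxy-4a-(phenylsulfinyl)perhydrochromene-4,7-dione (not isolated) | COc1c(/C=C/C(C)(C)O)cc([C@@H]2CC(=O)C3(S(=O)c4ccccc4)C(OC)CC(=O)CC3O2)cc1CC=C(C)C | intermediate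
23 | (2S)-2-Ar-4a-(phenylsulfinyl)-2,3,8,8a-tetrahydro-4H-chromene-4,7(4aH)-dione (C5=C6 enone, not isolated) | COc1c(/C=C/C(C)(C)O)cc([C@@H]2CC(=O)C3(S(=O)c4ccccc4)C=CC(=O)CC3O2)cc1CC=C(C)C | intermediate
24 | (2S)-2-Ar-2,3-dihydro-4H-chromene-4,7(8H)-dione (keto tautomer of 25, not isolated) | COc1c(/C=C/C(C)(C)O)cc([C@@H]2CC(=O)C3=C(CC(=O)C=C3)O2)cc1CC=C(C)C | intermediate
25 | (2S)-7-hydroxy-2-{3-[(E)-3-hydroxy-3-methylbut-1-en-1-yl]-4-methoxy-5-(3-methylbut-2-en-1-yl)phenyl}-2,3-dihydro-4H-chromen-4-one | COc1c(/C=C/C(C)(C)O)cc([C@@H]2CC(=O)c3ccc(O)cc3O2)cc1CC=C(C)C | target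

Total step count: 10. Longest linear sequence: 10 steps (1 → 25).

Steps most likely to fail

1. Step 10 (Proposed new method). The β-oxygenated sulfinyl enone may be too weak a dienophile, so that the diene is lost by hydrolysis or oligomerisation before it adds. The sulfoxide may eliminate towards C5 before methanol has been lost. Acid may also open the pyranone by β-elimination of the ring oxygen from C8a, or ionise the tertiary allylic alcohol.
Fallback, known chemistry only, setting out from aldehyde 11 and returning at 25: Claisen–Schmidt condensation of 11 with commercial 1-[4-(allyloxy)-2-hydroxyphenyl]ethanone (KOH, EtOH, rt) should give the 2'-hydroxychalcone (E)-1-[4-(allyloxy)-2-hydroxyphenyl]-3-Ar-prop-2-en-1-one F1. Sodium acetate in refluxing ethanol closes it by oxa-Michael addition to racemic 7-(allyloxy)-2-Ar-chroman-4-one F2. Pd(PPh3)4/morpholine removes the allyl ether to give racemic 7-hydroxy-2-Ar-chroman-4-one F3, and preparative HPLC on a polysaccharide chiral phase delivers the (2S)-enantiomer 25.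

2. Step 8. The palladium catalyst may be deactivated by sulfur, the iodide may be lost reductively, or sulfur may attack C6 of the vinylogous ester instead of coupling at C5.
Fallback, setting out from the non-isolated cycloadduct 13 of step 6 and returning at 18 (bypassing 14 and 16): instead of acid, the cold solution of 13 is treated with one equivalent of benzenesulfenyl chloride (CH2Cl2, −78 °C). This is the standard α-sulfenylation of a silyl enol ether, which is far more nucleophilic than the prenyl alkene, and should give (6S)-6-Ar-2-methoxy-3-(phenylthio)tetrahydro-4H-pyran-4-one F4. Catalytic camphorsulfonic acid in CH2Cl2 then ionises the acetal and expels methanol to give 18.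

3. Step 6. Facial selectivity may be eroded by an uncatalysed or hydroxyl-assisted background reaction, the catalyst may be inhibited by the tertiary hydroxyl, or the tertiary alcohol may undergo allylic ionisation during the acidic unmasking.
Fallback, setting out from 11 and returning at 14: a reagent-controlled boron aldol reaction in place of the cycloaddition. The enolate of (E)-4-chlorobut-3-en-2-one is formed with the appropriate antipode of diisopinocampheylboron chloride and i-Pr2NEt (Et2O, −78 °C, one extra equivalent to cover the free hydroxyl) and adds to the Si face of 11 to give (1E,5S)-1-chloro-5-hydroxy-5-Ar-pent-1-en-3-one F5. Silylation-triggered 6-endo addition–elimination (TMSOTf, i-Pr2NEt, −78 °C, mild aqueous work-up) then closes pyranone 14 with loss of hydrogen chloride.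

Further compounds
F1 | step 10 | (E)-1-[4-(allyloxy)-2-hydroxyphenyl]-3-Ar-prop-2-en-1-one | COc1c(/C=C/C(C)(C)O)cc(/C=C/C(=O)c2ccc(OCC=C)cc2O)cc1CC=C(C)C
F2 | step 10 | racemic 7-(allyloxy)-2-Ar-chroman-4-one | COc1c(/C=C/C(C)(C)O)cc(C2CC(=O)c3ccc(OCC=C)cc3O2)cc1CC=C(C)C
F3 | step 10 | racemic 7-hydroxy-2-Ar-chroman-4-one | COc1c(/C=C/C(C)(C)O)cc(C2CC(=O)c3ccc(O)cc3O2)cc1CC=C(C)C
F4 | step 8 | (6S)-6-Ar-2-methoxy-3-(phenylthio)tetrahydro-4H-pyran-4-one | COc1c(/C=C/C(C)(C)O)cc([C@@H]2CC(=O)C(Sc3ccccc3)C(OC)O2)cc1CC=C(C)C
F5 | step 6 | (1E,5S)-1-chloro-5-hydroxy-5-Ar-pent-1-en-3-one | COc1c(/C=C/C(C)(C)O)cc([C@@H](O)CC(=O)/C=C/Cl)cc1CC=C(C)C
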